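At the last reading, 25.0 min, the south run held 2.1% of substrate and the south-east run 0.3%, far less than the target in each . So I took the contest to lie between target and isomer of the product.

common to all: substrate 2.2 M; gas phase 200 mM (held)
- south: catalyst 18 mM; run made earlier
- south-east: catalyst 26 mM; run made earlier
- Friday's: catalyst 35 mM; time 30 min
- Sunday's: catalyst 35 mM; time 90 min

- south (time / min: target / %, substrate / %, isomer of the product / %): 6.00: 26.3, 18.7, 1.7; 12.0: 32.3, 7.5, 5.8; 20.0: 30.8, 2.0, 8.8; 25.0: 28.9, 2.1, 11.4
- south-east (time / min: target / %, substrate / %, isomer of the product / %): 6.00: 35.7, 14.4, 1.9; 12.0: 39.8, 3.7, 7.4; 20.0: 37.7, 1.7, 12.3; 25.0: 35.2, 0.3, 13.9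

(each reading ± 0.5 percentage points)

- percentages count the substrate that a species holds: one homo dimer counts as two
- at the start none of the gas is dissolved
- steps that have been proposed: gas phase <-> dissolved gas; substrate + dissolved gas + catalyst -> catalyst + target; 2 substrate -> homo dimer; target <-> isomer of the product

- which of these there is most of at the end, counted by the substrate in it, Friday's (target / isomer of the product / substrate)
- which of these there is most of at the end, counted by the substrate in it, Sunday's (target / isomer of the product / substrate)
- amount of the one of these that there is most of at the end, in percent of the substrate charged, Friday's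
- amount of the one of these that there is most of at the end, in percent of the substrate charged, Sunday's

I treated the isomer as a correction on the product and reckoned it by its share, [isomer]/([target]+[isomer]), which leaves the total out of the comparison. At 25.0 min the share was 0.283 in the south run and 0.283 in the south-east run, although the catalyst differed by a factor of 1.44. I therefore carried the share over to Friday's and Sunday's flasks, with 35 mM of catalyst. Averaged over both runs it went from 0.155 at 12.0 min to 0.283, a rise of 0.00988 min⁻¹. Continued in a straight line, it reached 0.5 at 47.0 min. This is my estimated crossing time, a straight-line estimate from scattered shares of when isomer and target stand equal.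

Then I turned the question round. For the isomer to lead in Friday's flask, the share had to rise at 0.0434 min⁻¹, which is 4.39 times the rate I read. For the target to keep its lead in Sunday's flask, the average rise after 25.0 min had to stay under 0.00334 min⁻¹, about a third of that rate. A resting share below 0.5, which is the thermodynamic side of kinetic against thermodynamic control, would do that, and these readings did not exclude it.

The forecast gave target at 38% (35% to 41%) for Friday's flask and isomer of the product at 35% (29% to 42%) for Sunday's. It took a rise of 0.013 per minute, steeper than mine, and said “The isomer fraction of the product does not depend on catalyst”.

Friday's flask gave target at 37.1%, with a share of 0.350. Sunday's gave isomer of the product at 33.9%, with a share of 0.594. The two times lay on either side of my estimate of 47.0 min .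

    gas phase ⇌ dissolved gas, rate k1*(csat - [dissolved gas]) (kL = 2.10 s⁻¹)
    substrate + dissolved gas + catalyst → catalyst + target (k = 0.530 M⁻² s⁻¹)
    2 substrate → homo dimer (k = 0.00150 M⁻¹ s⁻¹)
    target ⇌ isomer of the product (K = 1.80, k = 3.20 × 10⁻⁴ s⁻¹)

Reversing Friday's outcome took a later reading: at 80 min that flask held 32.9% isomer against 24.2% target. With 0.014 M of catalyst at 30 min, the share was 0.321 and target led with 24.9%. Neither of the two asked flasks was at rest. At 300 min Friday's flask held 36.7% isomer and 20.4% target, and at 900 min Sunday's flask had gained 2.8 percentage points of isomer to reach 36.7%.

The readings come from a simulation with made-up constants; scatter was added.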